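Remark on the chemistry: the enol silyl group of the key-step precursor is taken as triethylsilyl and not trimethylsilyl. This is a protecting-group change only; the skeleton, the bonds formed and the ring expanded are untouched.
Remark on the chemistry: the target has no stereocenter, so the carbinol centre of the intermediates is carried as the racemate and ring C2 of 8 and 9 as a pair of epimers.

## Structural features

The target is one fully substituted 4H-pyran-4-one ring: O1, C2 carrying a propanoyl group through its carbonyl carbon, C4 as the ring carbonyl, and bromine on C3, C5 and C6. There is no second ring and no stereocenter. The carbon skeleton is only a five-carbon ring array joined to a three-carbon acyl chain, so the problem is regiochemical. The C6–Br bond is a vinylogous acyl bromide and is open to addition–elimination by nucleophiles. The ring is also opened at C2 and C6 by amines, hydroxide and alkoxides, and all three C–Br bonds are sensitive to halogen–metal exchange and reduction. The three bromines differ electronically: C3 and C5 sit alpha to the carbonyl, whereas C6 next to the ring oxygen is an electrophilic carbon that electrophilic bromination does not reach. The key step exploits the triad C2–C3(Br)–C4(=O). Removing C3 with its bromine joins C2 to C4 and leaves a furan whose C2=C3 bond carries the ring oxygen at one end and an oxygen substituent at the other, that is, a 3-siloxyfuran. The C5–Br and C6–Br of the pyranone then map onto C4 and C5 of that furan, where the carbon next to oxygen can be brominated through deprotonation.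

## Logic of the disconnections

19 to 18: no skeletal bond is cut; the side-chain C=O is taken back to C–OH. A ketone conjugated to C2 would drain electron density from the ring bond that must react with the carbene and would not survive the organolithium steps. The gain is that every earlier compound carries a robust sp3 carbinol. The demand is a final oxidation that is neutral and non-nucleophilic, because C6–Br in 18 and 19 is easily displaced.

18 to 17: the side-chain O–Si bond is cut. A free hydroxyl would quench the lithium bases and react with the carbene. One protecting group then serves from step 2 to step 8. Its removal must avoid basic fluoride, which could attack C6.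

17 to 12 and 13: the ring bonds C2–C3 and C3–C4 are cut and the C3–Br unit is excised, which contracts the pyranone to a furan. C3 lies between the oxygen-bearing C2 and the carbonyl C4, which is the pattern a carbene insertion into an enol ether leaves behind. The gain is large: a six-membered tribromo heterocycle becomes an aromatic furan plus a one-carbon reagent. The forward step must select C2=C3 over C4=C5, the cyclopropane must open in the ring-expanding sense, and the base must not strip the enol silyl group or attack the product.

12 to 10: the C5–Br bond is cut. C5–H is the only ring hydrogen in 10 and is acidified by O1 and by the neighbouring bromine. The forward step must be a metalation followed by a Br+ donor, because electrophilic bromination of a 3-siloxyfuran would go to C2.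

10 to 9: the enol O–Si bond is cut. The aromatic siloxyfuran is the silyl enol ether of a furan-3(2H)-one, so a sensitive electron-rich furan is traded for a ketone that can be handled. Enolisation can only go toward C2, the sole sp3 alpha carbon.

9 to 8: the C4–Br bond is cut. C4 of 8 is the nucleophilic alpha carbon of a cyclic vinylogous ester, the one stage where the ring offers a built-in nucleophile at this position. The forward bromination must be faster at C4 than at C2 through the enol.

8 to 5: the C3–O bond is cut and replaced by C3–Br. That bromine is the same atom that directs the first lithiation, so it serves twice. The forward step needs a clean bromine–lithium exchange and an oxidation mild enough for 8.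

5 to 4: the O–Si bond is cut; this is a routine protection.

4 to 1 and 2: the bond between ring C2 and the carbinol carbon is cut. The carbinol carbon is a natural aldehyde electrophile and C2 of 1 is the kinetically acidic position. Two commercial compounds result, which together hold seven of the eight carbons of the target. The metalation must be run cold so that the lithiated bromofuran does not rearrange or open.

## Other disconnections considered

Alternative 1: The cut runs through C4–C5 and O1–C6, so that O1, C2, C3 and C4 come from an acylketene and C5 and C6 from an alkyne.
- Forward key step: the acyl Meldrum's acid A1 would be heated until it loses acetone and carbon dioxide. The acylketene A3 so formed would take up (bromoethynyl)trimethylsilane A2 across its ketene carbon and acyl oxygen to give the 6-bromo-5-silyl pyranone A4.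
- In favour: the approach is convergent, and the ring arrives with C6–Br, the bromine that is hardest to place. The side chain enters at the ketone oxidation level as a ketal, and the silyl group at C5 is a clean handle for ipso-bromination.
- Against: acylketenes combine smoothly only with strongly nucleophilic two-atom partners, and a bromo(silyl)alkyne is a weak one, so dimerisation of A3 or its recapture by acetone should compete. The regiochemistry rests on the beta-silicon effect alone. A4 would still need bromination at C3, bromodesilylation at C5 and ketal hydrolysis on a ring that already carries the sensitive C6–Br.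
- Structure: Alternative 1 addresses C6–Br more directly and is the better plan on side-chain oxidation level, but it leaves two bromines for later, whereas the chosen plan delivers all three with the ring.
- Mechanism: neither ring-forming step has direct precedent on its substrate class. The carbene adding to an electron-rich enol ether bond matches the polarity of its known relatives more closely, so the chosen step is judged somewhat safer, though not by a wide margin.
- Step economy: about six steps against nine, so Alternative 1 is the better of the two here.

Alternative 2: The cut is O1–C6 alone. The ring is unrolled into the eight-carbon chain A5, which carries a 1,3-dione, the side-chain ketone as a dimethyl ketal, one bromine between the carbonyls and a tribromovinyl terminus.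
- Forward key step: K2CO3 would enolise the dione toward the ketal-bearing carbonyl. The enol oxygen would add to the CBr2 carbon of the dibromo enone and bromide would be expelled, giving A6 with every bromine in place.
- In favour: the closure is an intramolecular vinylic substitution on a doubly activated acceptor, mild and well understood, and it mirrors a plausible biosynthesis. Only ketal hydrolysis would remain.
- Against: the burden moves to A5. A linear alpha-bromo-1,3-diketone with a tribromoacryloyl end is prone to retro-Claisen cleavage and dehydrobromination, and each bromine must be placed on an enolisable acyclic chain over several steps.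
- Structure: Alternative 2 is the equal or the better of the chosen plan, since all C–Br bonds and the correct side-chain oxidation level exist before ring closure.
- Mechanism: its key step is better precedented than the carbene insertion; this is a clear point for Alternative 2.
- Step economy: the chain synthesis should cost seven or more steps, so the total is no shorter than nine and probably longer. The risk is also spread over several labile intermediates, whereas the chosen plan keeps robust furans up to the key step.

Alternative 3: The cut is O1–C2 together with C3–Br and C5–Br. The ring opens to the (Z)-ethoxy enynone A7, whose enol ether oxygen is the future O1 and whose alkyne carbons are the future C2 and C3.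
- Forward key step: two equivalents of Br2 would be used. The first activates the alkyne, the enol ether oxygen attacks the distal alkyne carbon in 6-endo mode, and the oxonium ion loses its ethyl group to bromide. The second equivalent brominates C5, giving A8.
- In favour: electrophile-induced cyclisation of heteroatom-tethered ynones is an established route to 3-halo-4-pyranone-type rings. A7 should be reachable in about three steps, the ring and two C–Br bonds form in one flask, and the protecting group and endgame are those of the chosen plan.
- Against: A8 has hydrogen at C6, so the hardest bromine is left for a separate metalation–bromination on an electrophilic dibromopyranone. Br2 may add first to the electron-rich enol ether double bond, the Z geometry could be lost under HBr, and the silyl ether must survive the acid.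
- Structure: Alternative 3 is weaker, since only two of the three bromines come with the ring.
- Mechanism: the cyclisation type is better precedented than the carbene ring expansion; this is a point for Alternative 3.
- Step economy: about eight steps against nine, so it is equal or slightly better.

The chosen plan is preferred because C6–Br is installed by a reliable furan alpha-lithiation before the ring is expanded.

Key step: step 7

## Route

Step 1
Reactants: 1 3-bromofuran; 2 propanal
Product: 4 rac-1-(3-bromofuran-2-yl)propan-1-ol, via 3-bromo-2-lithiofuran 3 (not isolated)
Conditions: LiN(i-Pr)2, THF, −78 °C; then 2, −78 °C; H2O quench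
Reagents that add atoms: none
Why: Directed deprotonation by the lithium amide occurs at C2, which is both alpha to the ring oxygen and ortho to bromine, and at −78 °C the lithio species neither eliminates nor lets the halogen migrate; 1,2-addition to the aldehyde gives the secondary carbinol as a racemate, which is sufficient because this centre is oxidised away in step 9.

Step 2
Reactants: 4 rac-1-(3-bromofuran-2-yl)propan-1-ol
Product: 5 rac-{[1-(3-bromofuran-2-yl)propyl]oxy}(tert-butyl)dimethylsilane
Conditions: TBSCl, imidazole, DMF, 0 °C → rt
Reagents that add atoms: tert-butyldimethylsilyl chloride, CC(C)(C)[Si](C)(C)Cl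
Why: Standard imidazole-promoted silylation of a secondary alcohol; the tert-butyldimethylsilyl ether tolerates organolithiums, peroxide, N-bromo imide, amide bases and tert-butoxide, all of which follow.

Step 3
Reactants: 5 rac-{[1-(3-bromofuran-2-yl)propyl]oxy}(tert-butyl)dimethylsilane
Product: 8 2-[1-(tert-butyldimethylsilyloxy)propyl]furan-3(2H)-one (two racemic diastereomers), via 3-lithiofuran 6 (not isolated), via dimethyl furan-3-ylboronate 7 (not isolated)
Conditions: n-BuLi, THF, −78 °C; B(OMe)3, −78 → 0 °C; AcOH, 30% aq H2O2, 0 °C → rt
Reagents that add atoms: hydrogen peroxide, OO
Why: Bromine–lithium exchange at −78 °C outruns ring deprotonation, the borate traps 6, and ipso-oxidation of the boronate (1,2-shift of the furyl group from boron to oxygen) gives the 3-hydroxyfuran, which tautomerises to the furan-3(2H)-one; the weakly acidic peroxide medium spares the base-sensitive beta-alkoxy enone, and the new ring C2 centre is uncontrolled and is erased in step 5.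

Step 4
Reactants: 8 2-[1-(tert-butyldimethylsilyloxy)propyl]furan-3(2H)-one
Product: 9 4-bromo-2-[1-(tert-butyldimethylsilyloxy)propyl]furan-3(2H)-one (two racemic diastereomers)
Conditions: NBS (1.05 equiv), CH2Cl2, 0 °C, dark
Reagents that add atoms: N-bromosuccinimide, O=C1CCC(=O)N1Br
Why: Alpha-halogenation of a vinylogous ester: C4 is the nucleophilic terminus of the O1–C5=C4 enol ether unit, so Br+ adds there and loss of the C4 proton restores the enone, while the neutral, cold, acid-free medium keeps enolisation toward C2 slow.

Step 5
Reactants: 9 4-bromo-2-[1-(tert-butyldimethylsilyloxy)propyl]furan-3(2H)-one
Product: 10 rac-4-bromo-2-[1-(tert-butyldimethylsilyloxy)propyl]-3-(triethylsilyloxy)furan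
Conditions: Et3SiOTf, Et3N, CH2Cl2, −78 → 0 °C
Reagents that add atoms: triethylsilyl trifluoromethanesulfonate, CC[Si](CC)(CC)OS(=O)(=O)C(F)(F)F
Why: Soft enolisation and O-silylation: the silyl triflate activates the carbonyl, the amine removes the only sp3 alpha proton at C2, and aromatisation to the furan drives the reaction, so both epimers of 9 converge on one racemic compound.

Step 6
Reactants: 10 rac-4-bromo-2-[1-(tert-butyldimethylsilyloxy)propyl]-3-(triethylsilyloxy)furan
Product: 12 rac-4,5-dibromo-2-[1-(tert-butyldimethylsilyloxy)propyl]-3-(triethylsilyloxy)furan, via 5-lithiofuran 11 (not isolated)
Conditions: LiN(i-Pr)2, THF, −78 °C; BrCl2C–CCl2Br, −78 → −20 °C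
Reagents that add atoms: 1,2-dibromo-1,1,2,2-tetrachloroethane, ClC(Cl)(Br)C(Cl)(Cl)Br
Why: Directed metalation followed by electrophilic bromination: C5–H is the only ring hydrogen and, as in step 1, is alpha to oxygen and ortho to bromine, so the amide base gives 11, which takes Br+ from the polyhaloethane with loss of tetrachloroethene; direct electrophilic bromination is avoided because a 3-siloxyfuran would be attacked at C2.

Step 7
Reactants: 12 rac-4,5-dibromo-2-[1-(tert-butyldimethylsilyloxy)propyl]-3-(triethylsilyloxy)furan; 13 bromoform
Product: 17 rac-2,3,5-tribromo-6-[1-(tert-butyldimethylsilyloxy)propyl]-4H-pyran-4-one, via dibromocarbene 14 (not isolated), via tetrabromo-oxabicyclohexene adduct 15 (not isolated), via 3-bromo-4-siloxypyrylium bromide 16 (not isolated)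
Conditions: 13 (2–3 equiv), KOC(CH3)3 added in portions, hexane, −30 → 0 °C
Reagents that add atoms: none
Why: Proposed new method: the alkoxide converts bromoform into dibromocarbene 14, an electrophilic singlet carbene that should add in a concerted [2+1] manner to the most electron-rich pi bond of 12, the C2=C3 enol ether bond flanked by the ring oxygen and the siloxy group. The adduct 15 is a gem-dibromocyclopropane with an oxygen donor on each bridgehead and should ionise at once: the bromide syn to the five-membered ring departs while the shared C–C bond opens in the disrotatory sense of a cyclopropyl-to-allyl cation change, which gives the aromatic pyrylium ion 16. Bromide (or tert-butoxide) then removes the triethylsilyl group from oxygen and leaves 17. The six-membered ring therefore arises by one-carbon ring expansion (cheletropic addition followed by a two-electron electrocyclic opening) and not by a cyclisation, and the new bonds are C2–C3, C3–C4 and C3–Br. The closest known reaction types are the dihalocarbene ring expansion of cyclic silyl enol ethers to 2-halo-enones and the Ciamician–Dennstedt carbon insertion into pyrroles and indoles; the new element is a 3-siloxyfuran as the substrate. No stereocenter is created in 17, since the two bridgehead centres of 15 vanish on opening and the carbinol centre stays racemic. The step needs site selectivity between the two furan double bonds, and the substrate supplies it: the siloxy donor raises the nucleophilicity of C2=C3 while the two bromines on C4=C5 lower that of the other bond and shield it. The sp3 carbinol side chain keeps C2=C3 electron-rich, and the triethylsilyl enol ether should resist premature removal by tert-butoxide in hexane better than a trimethylsilyl group.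

Step 8
Reactants: 17 rac-2,3,5-tribromo-6-[1-(tert-butyldimethylsilyloxy)propyl]-4H-pyran-4-one
Product: 18 rac-2,3,5-tribromo-6-(1-hydroxypropyl)-4H-pyran-4-one
Conditions: 48% aq HF, MeCN, 0 °C
Reagents that add atoms: none
Why: Acid-mediated fluoride desilylation of a secondary silyl ether; the medium contains no base and no strong nucleophile, so the vinylogous acyl bromide at the ring carbon next to oxygen should not be substituted as it might be with a basic ammonium fluoride.

Step 9
Reactants: 18 rac-2,3,5-tribromo-6-(1-hydroxypropyl)-4H-pyran-4-one
Product: 19 2,3,5-tribromo-6-propanoyl-4H-pyran-4-one
Conditions: Dess–Martin periodinane, CH2Cl2, rt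
Reagents that add atoms: none
Why: Dess–Martin oxidation (ligand exchange at hypervalent iodine, then intramolecular removal of the carbinol hydrogen) is neutral and non-nucleophilic, which suits the electrophilic tribromopyranone, and it removes the only stereocenter to give the achiral target.

## Compound list

1 | 3-bromofuran | Brc1ccoc1 | starting material
2 | propanal | CCC=O | starting material
3 | 3-bromo-2-lithiofuran | [Li]c1occc1Br | intermediate (not isolated)
4 | rac-1-(3-bromofuran-2-yl)propan-1-ol | CCC(O)c1occc1Br | intermediate
5 | rac-{[1-(3-bromofuran-2-yl)propyl]oxy}(tert-butyl)dimethylsilane | CCC(O[Si](C)(C)C(C)(C)C)c1occc1Br | intermediate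
6 | rac-{2-[1-(tert-butyldimethylsilyloxy)propyl]furan-3-yl}lithium | CCC(O[Si](C)(C)C(C)(C)C)c1occc1[Li] | intermediate (not isolated)
7 | rac-dimethyl {2-[1-(tert-butyldimethylsilyloxy)propyl]furan-3-yl}boronate | CCC(O[Si](C)(C)C(C)(C)C)c1occc1B(OC)OC | intermediate (not isolated)
8 | 2-[1-(tert-butyldimethylsilyloxy)propyl]furan-3(2H)-one, two racemic diastereomers | CCC(O[Si](C)(C)C(C)(C)C)C1OC=CC1=O | intermediate
9 | 4-bromo-2-[1-(tert-butyldimethylsilyloxy)propyl]furan-3(2H)-one, two racemic diastereomers | CCC(O[Si](C)(C)C(C)(C)C)C1OC=C(Br)C1=O | intermediate
10 | rac-4-bromo-2-[1-(tert-butyldimethylsilyloxy)propyl]-3-(triethylsilyloxy)furan | CCC(O[Si](C)(C)C(C)(C)C)c1occ(Br)c1O[Si](CC)(CC)CC | intermediate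
11 | rac-{3-bromo-5-[1-(tert-butyldimethylsilyloxy)propyl]-4-(triethylsilyloxy)furan-2-yl}lithium | CCC(O[Si](C)(C)C(C)(C)C)c1oc([Li])c(Br)c1O[Si](CC)(CC)CC | intermediate (not isolated)
12 | rac-4,5-dibromo-2-[1-(tert-butyldimethylsilyloxy)propyl]-3-(triethylsilyloxy)furan | CCC(O[Si](C)(C)C(C)(C)C)c1oc(Br)c(Br)c1O[Si](CC)(CC)CC | intermediate
13 | bromoform | BrC(Br)Br | starting material
14 | dibromocarbene | Br[C]Br | intermediate (not isolated)
15 | 3,4,6,6-tetrabromo-1-[1-(tert-butyldimethylsilyloxy)propyl]-5-(triethylsilyloxy)-2-oxabicyclo[3.1.0]hex-3-ene, cis-fused, racemic diastereomers | CCC(O[Si](C)(C)C(C)(C)C)C12OC(Br)=C(Br)C1(O[Si](CC)(CC)CC)C2(Br)Br | intermediate (not isolated)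
16 | rac-2,3,5-tribromo-6-[1-(tert-butyldimethylsilyloxy)propyl]-4-(triethylsilyloxy)pyrylium bromide | CCC(O[Si](C)(C)C(C)(C)C)c1[o+]c(Br)c(Br)c(O[Si](CC)(CC)CC)c1Br.[Br-] | intermediate (not isolated)
17 | rac-2,3,5-tribromo-6-[1-(tert-butyldimethylsilyloxy)propyl]-4H-pyran-4-one | CCC(O[Si](C)(C)C(C)(C)C)c1oc(Br)c(Br)c(=O)c1Br | intermediate
18 | rac-2,3,5-tribromo-6-(1-hydroxypropyl)-4H-pyran-4-one | CCC(O)c1oc(Br)c(Br)c(=O)c1Br | intermediate
19 | 2,3,5-tribromo-6-propanoyl-4H-pyran-4-one | CCC(=O)c1oc(Br)c(Br)c(=O)c1Br | target

## Step count and least certain steps

Total step count: 9. Longest linear sequence: 9 steps, from 1 to 19.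

**Step 7 (key step).** Three things are most likely to go wrong:
- tert-butoxide may remove the enol silyl group before the carbene arrives, after which the furanolate is C-alkylated at C2 by the carbene instead of being cyclopropanated;
- carbene addition may be slow at a tetrasubstituted double bond flanked by the bulky silyloxypropyl group;
- the alkoxide may displace the bromide next to the ring oxygen of the product by addition–elimination.

The fallback abandons the ring expansion and uses known metalation chemistry on a preformed pyranone. It sets out from 2 and returns at 18. 3,5-Dibromo-4H-pyran-4-one F1, a known compound obtained by brominating the parent pyranone, would be magnesiated at the carbon next to the ring oxygen with TMPMgCl·LiCl in THF at −40 °C and added to propanal 2. This should give rac-3,5-dibromo-2-(1-hydroxypropyl)-4H-pyran-4-one F2. A second magnesiation of F2 at the remaining ring C–H with two equivalents of the same base, followed by 1,2-dibromo-1,1,2,2-tetrachloroethane, should give 18, which then enters step 9. Both operations rely on hindered magnesium amide metalation of chromone- and pyranone-type C–H bonds alpha to the ring oxygen, a known reaction type.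

**Step 4.** The likely failure is bromination at C2 through the aromatic 3-hydroxyfuran tautomer, or over-bromination, because the C2 hydrogen of 8 is enolisable and the enol reacts at C2. The fallback installs both bromines by directed metalation instead. It sets out from 8 and returns at 12, bypassing 9 and 10.
- 8 would be silylated with Et3SiOTf and Et3N to rac-2-[1-(tert-butyldimethylsilyloxy)propyl]-3-(triethylsilyloxy)furan F3.
- The only alpha hydrogen of F3 (C5) would be removed with s-BuLi in THF at −78 °C and the anion quenched with 1,2-dibromo-1,1,2,2-tetrachloroethane to give rac-5-bromo-2-[1-(tert-butyldimethylsilyloxy)propyl]-3-(triethylsilyloxy)furan F4.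
- LiN(i-Pr)2 at −78 °C would then remove the last ring hydrogen of F4, between the siloxy and bromo groups, and the same bromine donor would give 12.
- Migration of bromine in the lithiated species would lead to 11, which is brominated to 12 as well, so it does no harm.

**Step 3.** Two processes threaten this step: proton transfer within lithiofuran 6, which moves lithium to the alpha position before the borate is added, and degradation of the electron-rich furanol or the beta-alkoxy enone during the peroxide oxidation. The fallback separates the two events and avoids the lithio species. It sets out from 5 and returns at 8. Miyaura borylation of 5 (Pd(dppf)Cl2, bis(pinacolato)diboron, KOAc, 1,4-dioxane, 80 °C) should give the isolable rac-2-{2-[1-(tert-butyldimethylsilyloxy)propyl]furan-3-yl}-4,4,5,5-tetramethyl-1,3,2-dioxaborolane F5. F5 would then be oxidised under anhydrous conditions with trimethylamine N-oxide in THF and the borate hydrolysed with neutral buffer to give 8.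

**Step 8.** The risk is substitution at the bromine-bearing carbon next to the ring oxygen by fluoride or water, or incomplete cleavage of the hindered silyl ether. The fallback merges deprotection and oxidation. It sets out from 17 and returns at 19. Treating 17 with Jones reagent (CrO3 in aqueous H2SO4 and acetone, 0 °C) is a known direct conversion of secondary silyl ethers into ketones in a strongly acidic, fluoride-free medium. No new compound lies on the way.

## Further compounds

F1 | step 7 | 3,5-dibromo-4H-pyran-4-one | O=c1c(Br)cocc1Br
F2 | step 7 | rac-3,5-dibromo-2-(1-hydroxypropyl)-4H-pyran-4-one | CCC(O)c1occ(Br)c(=O)c1Br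
F3 | step 4 | rac-2-[1-(tert-butyldimethylsilyloxy)propyl]-3-(triethylsilyloxy)furan | CCC(O[Si](C)(C)C(C)(C)C)c1occc1O[Si](CC)(CC)CC
F4 | step 4 | rac-5-bromo-2-[1-(tert-butyldimethylsilyloxy)propyl]-3-(triethylsilyloxy)furan | CCC(O[Si](C)(C)C(C)(C)C)c1oc(Br)cc1O[Si](CC)(CC)CC
F5 | step 3 | rac-2-{2-[1-(tert-butyldimethylsilyloxy)propyl]furan-3-yl}-4,4,5,5-tetramethyl-1,3,2-dioxaborolane | CCC(O[Si](C)(C)C(C)(C)C)c1occc1B1OC(C)(C)C(C)(C)O1
F0 | step 8 | none | none
A1 | alternative 1 | 5-(2,2-dimethoxybutanoyl)-2,2-dimethyl-1,3-dioxane-4,6-dione | CCC(OC)(OC)C(=O)C1C(=O)OC(C)(C)OC1=O
A2 | alternative 1 | (bromoethynyl)trimethylsilane | C[Si](C)(C)C#CBr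
A3 | alternative 1 | 4,4-dimethoxy-3-oxohex-1-en-1-one | CCC(OC)(OC)C(=O)C=C=O
A4 | alternative 1 | 6-bromo-2-(1,1-dimethoxypropyl)-5-(trimethylsilyl)-4H-pyran-4-one | CCC(OC)(OC)c1cc(=O)c([Si](C)(C)C)c(Br)o1
A5 | alternative 2 | rac-1,1,2,4-tetrabromo-6,6-dimethoxyoct-1-ene-3,5-dione | CCC(OC)(OC)C(=O)C(Br)C(=O)C(Br)=C(Br)Br
A6 | alternative 2 | 2,3,5-tribromo-6-(1,1-dimethoxypropyl)-4H-pyran-4-one | CCC(OC)(OC)c1oc(Br)c(Br)c(=O)c1Br
A7 | alternative 3 | rac-(Z)-6-(tert-butyldimethylsilyloxy)-1-ethoxyoct-1-en-4-yn-3-one | CCO/C=C\C(=O)C#CC(CC)O[Si](C)(C)C(C)(C)C
A8 | alternative 3 | rac-3,5-dibromo-2-[1-(tert-butyldimethylsilyloxy)propyl]-4H-pyran-4-one | CCC(O[Si](C)(C)C(C)(C)C)c1occ(Br)c(=O)c1Br
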